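**Retrosynthetic overview**
- Endgame: the lactol stereocentre is set by a catalyst-controlled dynamic kinetic resolution (allyl carbonate formation) and unmasked by deallylation with Pd(PPh3)4; the hemifumarate is attached by Steglich esterification of the benzylic alcohol; the five-membered lactol ring is closed by acid from a formyl group and a tert-butyl ester.
- Key disconnection: the central seven-membered dioxepinone ring is cut at the ring A aryl–carbonyl bond and at the diaryl ether O–C(ring B) bond, giving the o-iodophenol 14 and the o-fluoroaryl formate 11.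
- Enabling feature (ring B numbered as a phthalide): C-4, which carries the ether oxygen, is ortho to the lactol carbon C-3 (a formyl group in the open form, so it activates a C-4 fluoride for SNAr) and ortho to the ester oxygen on C-5 (which can carry the lactone carbonyl carbon as a formate). In ring A the lactone carbonyl is ortho to the ether oxygen, and ring A comes from mirror-symmetric atranol, so mono-iodination gives one isomer.
- Ring order: rings A and B enter as arenes (atranol; 3-(benzyloxy)phenol elaborated by three directed metalations and one electrophilic fluorination), then the seven-membered ring (key step), then the five-membered lactol ring, then the stereocentre.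

Key step: step 10

Assumption: the lactol carbon is a hemiacylal that can epimerise through the ring-opened formyl acid, so it is set in the penultimate step, unmasked last under acidic, alkoxide-free conditions, and the product is kept cold and free of base.

**Route**

Step 1
Reactants: 1 3-(benzyloxy)phenol
Product: 2 1-(benzyloxy)-3-(methoxymethoxy)benzene
Conditions: MOMCl, iPr2NEt, CH2Cl2, 0 °C → rt
Reagents that add atoms: chloromethyl methyl ether, COCCl
Why: Williamson-type O-alkylation of the phenol with an α-chloro ether installs the methoxymethyl ether, which directs the next two metalations and is later removed by acid.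

Step 2
Reactants: 2 1-(benzyloxy)-3-(methoxymethoxy)benzene
Product: 4 {[2-(benzyloxy)-6-(methoxymethoxy)phenyl]methoxy}tri(propan-2-yl)silane, via aryllithium 3 (not isolated)
Conditions: n-BuLi, THF, 0 °C; then iPr3SiOCH2Cl, −78 °C → rt
Reagents that add atoms: (triisopropylsiloxy)methyl chloride, ClCO[Si](C(C)C)(C(C)C)C(C)C
Why: Directed ortho-metalation should occur at the carbon between the two alkoxy groups (cooperative coordination), and the aryllithium should be C-alkylated by the α-chloro ether as it is by chloromethyl methyl ether.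

Step 3
Reactants: 4 {[2-(benzyloxy)-6-(methoxymethoxy)phenyl]methoxy}tri(propan-2-yl)silane
Product: 6 tert-butyl 4-(benzyloxy)-2-(methoxymethoxy)-3-({[tri(propan-2-yl)silyl]oxy}methyl)benzoate, via aryllithium 5 (not isolated)
Conditions: s-BuLi, TMEDA, THF, −78 °C; then Boc2O, −78 °C
Reagents that add atoms: di-tert-butyl dicarbonate, CC(C)(C)OC(=O)OC(=O)OC(C)(C)C
Why: Directed ortho-metalation next to the methoxymethyl ether (a stronger director than the benzyl ether) followed by acylation with the dicarbonate should give the tert-butyl ester directly.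

Step 4
Reactants: 6 tert-butyl 4-(benzyloxy)-2-(methoxymethoxy)-3-({[tri(propan-2-yl)silyl]oxy}methyl)benzoate
Product: 7 tert-butyl 4-(benzyloxy)-5-fluoro-2-(methoxymethoxy)-3-({[tri(propan-2-yl)silyl]oxy}methyl)benzoate
Conditions: Selectfluor, NaHCO3, MeCN, 0 °C → rt
Reagents that add atoms: 1-(chloromethyl)-4-fluoro-1,4-diazoniabicyclo[2.2.2]octane bis(tetrafluoroborate), F[N+]12CC[N+](CCl)(CC1)CC2.F[B-](F)(F)F.F[B-](F)(F)F
Why: Electrophilic aromatic fluorination should go to the only activated free position (ortho to the benzyloxy group, para to the methoxymethoxy group), since the other ring CH is meta to both oxygens.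

Step 5
Reactants: 7 tert-butyl 4-(benzyloxy)-5-fluoro-2-(methoxymethoxy)-3-({[tri(propan-2-yl)silyl]oxy}methyl)benzoate
Product: 9 tert-butyl 4-(benzyloxy)-3-fluoro-2-formyl-6-(methoxymethoxy)-5-({[tri(propan-2-yl)silyl]oxy}methyl)benzoate, via aryllithium 8 (not isolated)
Conditions: LiTMP, THF, −78 °C; then DMF, −78 °C; H2O
Reagents that add atoms: N,N-dimethylformamide, CN(C)C=O
Why: Directed ortho-metalation removes the last ring proton, which is flanked by fluorine and the ester and is the most acidic site, and formylation at −78 °C should outrun loss of lithium fluoride.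

Step 6
Reactants: 9 tert-butyl 4-(benzyloxy)-3-fluoro-2-formyl-6-(methoxymethoxy)-5-({[tri(propan-2-yl)silyl]oxy}methyl)benzoate
Product: 10 tert-butyl 3-fluoro-2-formyl-4-hydroxy-6-(methoxymethoxy)-5-({[tri(propan-2-yl)silyl]oxy}methyl)benzoate
Conditions: H2 (1 atm), 10% Pd/C, EtOAc, rt
Reagents that add atoms: none
Why: Hydrogenolysis of the aryl benzyl ether should be faster than reduction of the hindered aldehyde, and the C–F bond, silyl ether, methoxymethyl ether and tert-butyl ester are inert.

Step 7
Reactants: 10 tert-butyl 3-fluoro-2-formyl-4-hydroxy-6-(methoxymethoxy)-5-({[tri(propan-2-yl)silyl]oxy}methyl)benzoate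
Product: 11 tert-butyl 3-fluoro-2-formyl-4-(formyloxy)-6-(methoxymethoxy)-5-({[tri(propan-2-yl)silyl]oxy}methyl)benzoate
Conditions: HCO2H/Ac2O (premixed, 50 °C); then 10, NaOAc (cat.), THF, 0 °C → rt; used crude
Reagents that add atoms: acetic formic anhydride (from formic acid and acetic anhydride), CC(=O)OC=O
Why: O-formylation of the only free phenol by the mixed anhydride is the standard preparation of aryl formates.

Step 8
Reactants: 12 atranol (2,6-dihydroxy-4-methylbenzaldehyde)
Product: 13 2,6-dihydroxy-3-iodo-4-methylbenzaldehyde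
Conditions: NIS (1.0 equiv), MeCN, 0 °C
Reagents that add atoms: N-iodosuccinimide, O=C1CCC(=O)N1I
Why: Electrophilic iodination should give one isomer because the two free ring positions of atranol are equivalent, each ortho to one hydroxyl and para to the other.

Step 9
Reactants: 13 2,6-dihydroxy-3-iodo-4-methylbenzaldehyde
Product: 14 2-hydroxy-3-iodo-4-methyl-6-{[tri(propan-2-yl)silyl]oxy}benzaldehyde
Conditions: TIPSCl, imidazole, DMF, 0 °C
Reagents that add atoms: chlorotri(propan-2-yl)silane, CC(C)[Si](Cl)(C(C)C)C(C)C
Why: The bulky silyl chloride should react at the less hindered hydroxyl, since the other is flanked by iodine and the formyl group.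

Step 10
Reactants: 11 tert-butyl 3-fluoro-2-formyl-4-(formyloxy)-6-(methoxymethoxy)-5-({[tri(propan-2-yl)silyl]oxy}methyl)benzoate; 14 2-hydroxy-3-iodo-4-methyl-6-{[tri(propan-2-yl)silyl]oxy}benzaldehyde
Product: 16 tert-butyl 4,6-diformyl-3-hydroxy-8-(methoxymethoxy)-1-methyl-11-oxo-9-({[tri(propan-2-yl)silyl]oxy}methyl)-11H-dibenzo[b,e][1,4]dioxepine-7-carboxylate, via depside 15 (not isolated)
Conditions: Pd(OAc)2 (5 mol %), Xantphos (6 mol %), Et3N, MeCN, 50 °C, closed vessel; then Cs2CO3, DMF, 70 °C; aq. citric acid
Reagents that add atoms: none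
Why: Et3N fragments formate 11 into the phenoxide of 10 and CO, zerovalent palladium formed from Pd(OAc)2 and Xantphos inserts into the C–I bond of 14, takes up the CO and is captured by that phenoxide, so the former formyl carbon becomes bonded to ring A while it stays on the ring B oxygen (depside 15); this is the CO-free aryloxycarbonylation of aryl halides with aryl formates. Cs2CO3 then ionises the ring A hydroxyl ortho to the new ester, which displaces fluoride from the ring B carbon ortho to the coplanar formyl group by addition–elimination through a Meisenheimer anion (7-exo closure of the dioxepinone ring); carbonylation/SNAr domino sequences and SNAr closures of depsidones are the closest precedents. No stereocentre is formed. Chemoselectivity in the acyl capture should be secured by the silyl ether on the second ring A hydroxyl and by the hindrance of the hydroxyl next to iodine. Site selectivity in the closure (the C–F carbon rather than Smiles-type ipso attack at the ester-bearing carbon of ring B) should be secured because the tert-butyl ester para to that carbon is twisted out of conjugation by its two ortho substituents, whereas the C–F carbon has the conjugating formyl group and the better nucleofuge for the addition step. The fluoride set free is consumed by the aryl silyl ether (Si–F bond formation), which unmasks the ring A phenol and spares the alkyl silyl ether.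

Step 11
Reactants: 16 tert-butyl 4,6-diformyl-3-hydroxy-8-(methoxymethoxy)-1-methyl-11-oxo-9-({[tri(propan-2-yl)silyl]oxy}methyl)-11H-dibenzo[b,e][1,4]dioxepine-7-carboxylate
Product: 17 tert-butyl 4,6-diformyl-3-hydroxy-9-(hydroxymethyl)-8-(methoxymethoxy)-1-methyl-11-oxo-11H-dibenzo[b,e][1,4]dioxepine-7-carboxylate
Conditions: HF·pyridine, pyridine, THF, 0 °C → rt
Reagents that add atoms: none
Why: Buffered fluoride cleaves the primary silyl ether (also any aryl silyl ether left from step 10), while the methoxymethyl ether, tert-butyl ester and depsidone lactone are stable.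

Step 12
Reactants: 18 (2E)-4-tert-butoxy-4-oxobut-2-enoic acid
Product: 19 tert-butyl prop-2-en-1-yl (2E)-but-2-enedioate
Conditions: allyl bromide, K2CO3, DMF, rt
Reagents that add atoms: allyl bromide, C=CCBr
Why: SN2 alkylation of the carboxylate gives the mixed diester without touching the E double bond.

Step 13
Reactants: 19 tert-butyl prop-2-en-1-yl (2E)-but-2-enedioate
Product: 20 (2E)-4-oxo-4-(prop-2-en-1-yloxy)but-2-enoic acid
Conditions: TFA, CH2Cl2, rt
Reagents that add atoms: none
Why: Acidolysis of the tert-butyl ester by loss of the tert-butyl cation leaves the allyl ester and the alkene geometry intact.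

Step 14
Reactants: 17 tert-butyl 4,6-diformyl-3-hydroxy-9-(hydroxymethyl)-8-(methoxymethoxy)-1-methyl-11-oxo-11H-dibenzo[b,e][1,4]dioxepine-7-carboxylate; 20 (2E)-4-oxo-4-(prop-2-en-1-yloxy)but-2-enoic acid
Product: 21 [7-(tert-butoxycarbonyl)-4,6-diformyl-3-hydroxy-8-(methoxymethoxy)-1-methyl-11-oxo-11H-dibenzo[b,e][1,4]dioxepin-9-yl]methyl prop-2-en-1-yl (2E)-but-2-enedioate
Conditions: EDC·HCl, DMAP (cat.), CH2Cl2, 0 °C
Reagents that add atoms: none
Why: In this Steglich esterification the primary benzylic alcohol should be acylated in preference to the ring A phenol, which is hydrogen-bonded to the ortho formyl group.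

Step 15
Reactants: 21 [7-(tert-butoxycarbonyl)-4,6-diformyl-3-hydroxy-8-(methoxymethoxy)-1-methyl-11-oxo-11H-dibenzo[b,e][1,4]dioxepin-9-yl]methyl prop-2-en-1-yl (2E)-but-2-enedioate
Product: 23 racemic lactol (salazinic acid esterified at the benzylic oxygen with allyl hydrogen fumarate), via formyl acid 22 (not isolated)
Conditions: TFA/CH2Cl2/H2O (10:10:1), 0 °C → rt
Reagents that add atoms: none
Why: Acidolysis removes the methoxymethyl ether and the tert-butyl ester, and the freed carboxylic acid adds to the ortho formyl group (ring-chain tautomerism, cyclic form favoured) to close the five-membered lactol ring as the racemate; the allyl ester is stable to acid.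

Step 16
Reactants: 23 racemic lactol
Product: 24 tris(allyl carbonate) of 23 with the lactol carbon in the spatial arrangement of the target (S by the sequence rule, because the carbonate oxygen outranks the lactone oxygen)
Conditions: HyperBTM [cis-2-phenyl-3-(propan-2-yl)-3,4-dihydro-2H-benzo[4,5]thiazolo[3,2-a]pyrimidine] (10 mol %, one enantiomer, whichever gives the S carbonate), diallyl dicarbonate (4 equiv), iPr2NEt (20 mol %), CHCl3, −30 °C → rt
Reagents that add atoms: diallyl dicarbonate, C=CCOC(=O)OC(=O)OCC=C
Why: Proposed new method: the dicarbonate should acylate the isothiourea to a chiral N-allyloxycarbonyl isothiouronium ion that transfers the carbonate group faster to one lactol enantiomer, while the two enantiomers interconvert through formyl acid 22 under amine catalysis (dynamic kinetic resolution), so the catalyst controls the configuration at the lactol carbon and the two phenols are carbonylated without stereochemical consequence; the closest known reactions are the acylative dynamic kinetic resolution of 3-hydroxyphthalides and related lactols with chiral acyl-transfer catalysts and the isothiourea-catalysed enantioselective transfer of alkoxycarbonyl groups.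

Step 17
Reactants: 24 tris(allyl carbonate)
Product: 25 CNP0379578.1 (R-configured lactol of salazinic acid mono-fumarate)
Conditions: Pd(PPh3)4 (5 mol %), TolSO2H (6 equiv, freshly liberated), THF, 0 °C
Reagents that add atoms: none
Why: In this Tsuji–Trost deallylation zerovalent palladium ionises the four allyl–oxygen bonds and the sulfinic acid traps the allyl groups and protonates the carbonate half-esters, which lose CO2; no bond to the lactol carbon is broken and no lactol alkoxide forms, so the configuration set in step 16 should be retained.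

**Compound list**

1 | 3-(benzyloxy)phenol | Oc1cccc(OCc2ccccc2)c1 | starting material
2 | 1-(benzyloxy)-3-(methoxymethoxy)benzene | COCOc1cccc(OCc2ccccc2)c1 | intermediate
3 | [2-(benzyloxy)-6-(methoxymethoxy)phenyl]lithium | [Li]c1c(OCOC)cccc1OCc1ccccc1 | intermediate
4 | {[2-(benzyloxy)-6-(methoxymethoxy)phenyl]methoxy}tri(propan-2-yl)silane | COCOc1cccc(OCc2ccccc2)c1CO[Si](C(C)C)(C(C)C)C(C)C | intermediate
5 | [4-(benzyloxy)-2-(methoxymethoxy)-3-({[tri(propan-2-yl)silyl]oxy}methyl)phenyl]lithium | [Li]c1ccc(OCc2ccccc2)c(CO[Si](C(C)C)(C(C)C)C(C)C)c1OCOC | intermediate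
6 | tert-butyl 4-(benzyloxy)-2-(methoxymethoxy)-3-({[tri(propan-2-yl)silyl]oxy}methyl)benzoate | CC(C)(C)OC(=O)c1ccc(OCc2ccccc2)c(CO[Si](C(C)C)(C(C)C)C(C)C)c1OCOC | intermediate
7 | tert-butyl 4-(benzyloxy)-5-fluoro-2-(methoxymethoxy)-3-({[tri(propan-2-yl)silyl]oxy}methyl)benzoate | CC(C)(C)OC(=O)c1cc(F)c(OCc2ccccc2)c(CO[Si](C(C)C)(C(C)C)C(C)C)c1OCOC | intermediate
8 | [3-(benzyloxy)-6-(tert-butoxycarbonyl)-2-fluoro-5-(methoxymethoxy)-4-({[tri(propan-2-yl)silyl]oxy}methyl)phenyl]lithium | CC(C)(C)OC(=O)c1c([Li])c(F)c(OCc2ccccc2)c(CO[Si](C(C)C)(C(C)C)C(C)C)c1OCOC | intermediate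
9 | tert-butyl 4-(benzyloxy)-3-fluoro-2-formyl-6-(methoxymethoxy)-5-({[tri(propan-2-yl)silyl]oxy}methyl)benzoate | CC(C)(C)OC(=O)c1c(C=O)c(F)c(OCc2ccccc2)c(CO[Si](C(C)C)(C(C)C)C(C)C)c1OCOC | intermediate
10 | tert-butyl 3-fluoro-2-formyl-4-hydroxy-6-(methoxymethoxy)-5-({[tri(propan-2-yl)silyl]oxy}methyl)benzoate | CC(C)(C)OC(=O)c1c(C=O)c(F)c(O)c(CO[Si](C(C)C)(C(C)C)C(C)C)c1OCOC | intermediate
11 | tert-butyl 3-fluoro-2-formyl-4-(formyloxy)-6-(methoxymethoxy)-5-({[tri(propan-2-yl)silyl]oxy}methyl)benzoate | CC(C)(C)OC(=O)c1c(C=O)c(F)c(OC=O)c(CO[Si](C(C)C)(C(C)C)C(C)C)c1OCOC | intermediate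
12 | atranol (2,6-dihydroxy-4-methylbenzaldehyde) | Cc1cc(O)c(C=O)c(O)c1 | starting material
13 | 2,6-dihydroxy-3-iodo-4-methylbenzaldehyde | Cc1cc(O)c(C=O)c(O)c1I | intermediate
14 | 2-hydroxy-3-iodo-4-methyl-6-{[tri(propan-2-yl)silyl]oxy}benzaldehyde | Cc1cc(O[Si](C(C)C)(C(C)C)C(C)C)c(C=O)c(O)c1I | intermediate
15 | depside: 4-(tert-butoxycarbonyl)-2-fluoro-3-formyl-5-(methoxymethoxy)-6-({[tri(propan-2-yl)silyl]oxy}methyl)phenyl 3-formyl-2-hydroxy-6-methyl-4-{[tri(propan-2-yl)silyl]oxy}benzoate | Cc1cc(O[Si](C(C)C)(C(C)C)C(C)C)c(C=O)c(O)c1C(=O)Oc1c(F)c(C=O)c(C(=O)OC(C)(C)C)c(OCOC)c1CO[Si](C(C)C)(C(C)C)C(C)C | intermediate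
16 | tert-butyl 4,6-diformyl-3-hydroxy-8-(methoxymethoxy)-1-methyl-11-oxo-9-({[tri(propan-2-yl)silyl]oxy}methyl)-11H-dibenzo[b,e][1,4]dioxepine-7-carboxylate | Cc1cc(O)c(C=O)c2c1C(=O)Oc1c(CO[Si](C(C)C)(C(C)C)C(C)C)c(OCOC)c(C(=O)OC(C)(C)C)c(C=O)c1O2 | intermediate
17 | tert-butyl 4,6-diformyl-3-hydroxy-9-(hydroxymethyl)-8-(methoxymethoxy)-1-methyl-11-oxo-11H-dibenzo[b,e][1,4]dioxepine-7-carboxylate | Cc1cc(O)c(C=O)c2c1C(=O)Oc1c(CO)c(OCOC)c(C(=O)OC(C)(C)C)c(C=O)c1O2 | intermediate
18 | (2E)-4-tert-butoxy-4-oxobut-2-enoic acid (mono-tert-butyl fumarate) | CC(C)(C)OC(=O)/C=C/C(=O)O | starting material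
19 | tert-butyl prop-2-en-1-yl (2E)-but-2-enedioate | C=CCOC(=O)/C=C/C(=O)OC(C)(C)C | intermediate
20 | (2E)-4-oxo-4-(prop-2-en-1-yloxy)but-2-enoic acid (allyl hydrogen fumarate) | C=CCOC(=O)/C=C/C(=O)O | intermediate
21 | [7-(tert-butoxycarbonyl)-4,6-diformyl-3-hydroxy-8-(methoxymethoxy)-1-methyl-11-oxo-11H-dibenzo[b,e][1,4]dioxepin-9-yl]methyl prop-2-en-1-yl (2E)-but-2-enedioate | Cc1cc(O)c(C=O)c2c1C(=O)Oc1c(COC(=O)/C=C/C(=O)OCC=C)c(OCOC)c(C(=O)OC(C)(C)C)c(C=O)c1O2 | intermediate
22 | 4,6-diformyl-3,8-dihydroxy-1-methyl-11-oxo-9-({[(2E)-4-oxo-4-(prop-2-en-1-yloxy)but-2-enoyl]oxy}methyl)-11H-dibenzo[b,e][1,4]dioxepine-7-carboxylic acid | Cc1cc(O)c(C=O)c2c1C(=O)Oc1c(COC(=O)/C=C/C(=O)OCC=C)c(O)c(C(=O)O)c(C=O)c1O2 | intermediate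
23 | racemic lactol: salazinic acid esterified at the benzylic oxygen with allyl hydrogen fumarate (lactol carbon racemic) | Cc1cc(O)c(C=O)c2c1C(=O)Oc1c(COC(=O)/C=C/C(=O)OCC=C)c(O)c3c(c1O2)C(O)OC3=O | intermediate
24 | tris(allyl carbonate) of 23 (both phenols and the lactol oxygen), lactol carbon S | Cc1cc(OC(=O)OCC=C)c(C=O)c2c1C(=O)Oc1c(COC(=O)/C=C/C(=O)OCC=C)c(OC(=O)OCC=C)c3c(c1O2)[C@H](OC(=O)OCC=C)OC3=O | intermediate
25 | CNP0379578.1: salazinic acid mono-ester of fumaric acid at the benzylic oxygen, lactol carbon R | Cc1cc(O)c(C=O)c2c1C(=O)Oc1c(COC(=O)/C=C/C(=O)O)c(O)c3c(c1O2)[C@H](O)OC3=O | target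

**Step count and risks**

Total step count: 17. Longest linear sequence: 13 steps (steps 1–7, 10, 11, 14–17).

Steps most likely to fail:

Step 16. The carbonate transfer may not discriminate the two lactol enantiomers, or background carbonylation through the ring-opened carboxylate may erode the selectivity; the sense of induction is to be established on the first run. Fallback with known chemistry: from 23, DMAP-catalysed carbonylation with diallyl dicarbonate in CH2Cl2 gives the racemic tris(allyl carbonate) F1. Its enantiomers, which are configurationally stable acylals, are separated by preparative chromatography on a chiral stationary phase. The S enantiomer is 24, where the route is rejoined.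

Step 10. Intermolecular acyl capture by a ring A hydroxyl may give oligomers, or Smiles-type ipso attack at the ester-bearing carbon of ring B may compete with displacement of fluoride. Fallback that forms the ether first: from 12 (in excess, its two hydroxyls being equivalent) and 9, K2CO3 in DMF at 90 °C gives the diaryl ether F2 by SNAr. Hydrogenolysis (H2, Pd/C) gives the phenol F3. NIS iodinates ring A para to its free hydroxyl to give the iodide F4. Pd(OAc)2, Xantphos, CO (1 atm) and Et3N in toluene at 80 °C then close the lactone by intramolecular aryloxycarbonylation, returning to the route at 16.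

Step 2. The hindered aryllithium may attack silicon or decompose the chloromethyl ether by α-elimination instead of undergoing C-alkylation. Fallback that brings the carbon in at the aldehyde level: from 2, lithiation as in step 2 and quenching with DMF give the aldehyde F5. NaBH4 in MeOH gives the benzylic alcohol F6. TIPSCl and imidazole return to the route at 4.

**Further compounds**

F1 | step 16 | racemic tris(allyl carbonate) of 23 | Cc1cc(OC(=O)OCC=C)c(C=O)c2c1C(=O)Oc1c(COC(=O)/C=C/C(=O)OCC=C)c(OC(=O)OCC=C)c3c(c1O2)C(OC(=O)OCC=C)OC3=O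
F2 | step 10 | tert-butyl 4-(benzyloxy)-2-formyl-3-(2-formyl-3-hydroxy-5-methylphenoxy)-6-(methoxymethoxy)-5-({[tri(propan-2-yl)silyl]oxy}methyl)benzoate | Cc1cc(O)c(C=O)c(Oc2c(C=O)c(C(=O)OC(C)(C)C)c(OCOC)c(CO[Si](C(C)C)(C(C)C)C(C)C)c2OCc2ccccc2)c1
F3 | step 10 | tert-butyl 2-formyl-3-(2-formyl-3-hydroxy-5-methylphenoxy)-4-hydroxy-6-(methoxymethoxy)-5-({[tri(propan-2-yl)silyl]oxy}methyl)benzoate | Cc1cc(O)c(C=O)c(Oc2c(C=O)c(C(=O)OC(C)(C)C)c(OCOC)c(CO[Si](C(C)C)(C(C)C)C(C)C)c2O)c1
F4 | step 10 | tert-butyl 2-formyl-3-(2-formyl-3-hydroxy-6-iodo-5-methylphenoxy)-4-hydroxy-6-(methoxymethoxy)-5-({[tri(propan-2-yl)silyl]oxy}methyl)benzoate | Cc1cc(O)c(C=O)c(Oc2c(C=O)c(C(=O)OC(C)(C)C)c(OCOC)c(CO[Si](C(C)C)(C(C)C)C(C)C)c2O)c1I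
F5 | step 2 | 2-(benzyloxy)-6-(methoxymethoxy)benzaldehyde | O=Cc1c(OCOC)cccc1OCc1ccccc1
F6 | step 2 | [2-(benzyloxy)-6-(methoxymethoxy)phenyl]methanol | OCc1c(OCOC)cccc1OCc1ccccc1
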